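## Structural features

The target is a C24 acid built on two saturated oxygen heterocycles, a 1,2-dioxane (O1, O2, C3–C6) and a tetrahydrofuran (O, C7–C10), joined directly through the C6–C7 bond. C3 carries the acetic acid arm (C2, C1), and C10 carries an unbranched C14 chain (C11–C24) with a conjugated (17Z,19E)-diene and an isolated terminal alkene at C23. There are four stereocentres (3S,6S,7S,10R): C6 and C7 are contiguous and threo, C3 and C6 are trans on the dioxane (both substituents equatorial), and C7 and C10 are trans on the tetrahydrofuran. The fragile groups are the O–O bond (phosphines, low-valent metals, hydrides, hydrogenation, strong base), the β-peroxy acid unit C1–C3 (retro-Michael ring opening through the C2 enolate) and the Z,E-diene (radicals, dioxygen, acid, isomerisation). The real difficulty is to put a peroxide oxygen on C6, a secondary carbon next to the oxygen-bearing C7, and to close the six-membered peroxide with the right C3/C6 relationship before the oxidisable diene exists. The key step uses the fact that C3–C4–C5–C6 of the dioxane can be drawn as a cyclobutane whose C3–C6 bond has been replaced by O–O, with C3 at the aldehyde oxidation level. A 2-(tetrahydrofuran-2-yl)cyclobutanol therefore maps onto the 1,2-dioxan-3-ol by insertion of O2.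

## Logic of the disconnections

27 is taken back to 26 by cutting the C1–OH bond of the carboxyl group (ester hydrolysis forward). A free acid would interfere with the ylide base of the preceding step. The gain is a neutral, chromatographable intermediate. The demand is a hydrolysis mild enough to spare the O–O bond, the C3 centre and the diene.

26 is cut at C17=C18 into 21 (through 25) and 24. This is the only Z alkene, and it lies between a saturated carbon and a diene, so a non-stabilised ylide at C17 with an enal at C18 is the polarity that gives Z. The cut removes every oxidisable alkene from the peroxide-forming part of the route. The forward step must be salt-free, cold, and run with less than one equivalent of base so that C2 is not deprotonated.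

24 is cut at C19=C20 into 22 and 23. A stabilised ylide gives the E enal in one step from catalogue compounds. The only demand is to stop at mono-homologation.

21 goes back through 20 and 19 to 18 by exchanging C17–P for C17–I and then C17–O. These are changes at a primary carbon remote from all stereocentres, and they let the C17 oxygen travel as a robust silyl ether from step 1. The demand is that the phosphorus reagents react at C17 faster than they reduce the O–O bond.

18 is taken back to its C3 epimer mixture 17, which is cut at C2–C3 into 15 and 16. C3 is the acetal-type carbon of the peroxide ring and can act as an electrophile (peroxycarbenium ion) toward an acetate enolate equivalent. The gain is a two-carbon arm from a commercial reagent and no need for C3 control at the bond-forming stage. The demands are exocyclic ionisation and a later equilibration of the β-peroxy ester to the trans isomer by reversible ring opening.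

15 goes back to 14 by removing the acetyl group, which only turns the hemiacetal hydroxyl into a leaving group.

14 is disconnected at O–C6 and O–C3 and the C3–C6 bond is restored, giving 12. This is the strategic cut: it removes the peroxide, one ring and the C6 centre in one operation and leaves a cyclobutanol whose ring stereochemistry is irrelevant. The forward step must cleave C3–C6 rather than C3–C4 and capture O2 at C6. It cannot be expected to control C6, so a separation is part of the plan, and no alkene may be present.

12 goes back to 11 (C3–H, hydride reduction), and 11 is cut at C3–C6 and C5–C6 into 7 and 8. The aldehyde carbon C6 accepts a cyclopropylidene unit and one ring bond then migrates to it, so the four-membered ring comes from an aldehyde in one operation. The demands are no epimerisation of the α-alkoxy aldehyde at C7 and a ring expansion that tolerates the oxygen on C7.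

7 goes back to 6 (oxidation level at C6), and 6 is cut at O–C7 and C6–O(H) to give 5. Cutting here rather than at C10–C11 lets the existing C10 centre set C7 through a cyclisation with an inherent 2,5-trans preference, instead of an alkylation of a ring oxocarbenium ion whose facial bias is weak. The demand is a trans-selective oxidative cyclisation that stops at the primary alcohol.

5 is cut at C11–C12 into 3 and 2 (as 4). The C10 centre is bought with 3, and the cut lies between two methylene groups, where copper-catalysed epoxide opening is reliable. The demand is attack at the terminal epoxide carbon only.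

2 goes back to 1 by removal of the silyl group.

## Other disconnections considered

Alternative 1: The tetrahydrofuran is opened at O–C7 and the C6 oxygen is removed, leading to the open-chain (6Z) hydroxy pentaenoate A2.
- Forward key step: Re2O7 with trifluoroacetic anhydride would convert the C10 carbinol of A2 into a perrhenate ester that adds syn across C6=C7. This would give the 2,5-trans tetrahydrofuran A1 with an erythro C6 carbinol and the C2=C3 enoate intact.
- In its favour: C7 and C6 are created together and stereospecifically from alkene geometry and the C10 centre. The whole polyene tail is present before any peroxide exists, so no phosphorus reagent meets the O–O bond. The enoate is ready for a peroxide conjugate addition.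
- Against it here: the C6 oxygen of A1 is a hydroxyl of the wrong configuration. The peroxide would still have to enter by SN2 displacement with inversion at a secondary carbon next to the ring oxygen, where elimination and participation of the ring oxygen compete. The acidic heptavalent rhenium reagent must coexist with four other alkenes, including the conjugated diene. The later peroxide conjugate addition leaves C3 under the same thermodynamic control as in the chosen plan.
- Comparison: on C6 stereocontrol the alternative is better in principle (stereospecific addition then stereospecific inversion, against unselective radical capture of O2), and it is also better at keeping phosphines away from the peroxide. On C3 the two are equal. On the peroxide-forming event the chosen plan is stronger, since both oxygens come from O2 in one catalytic step with no substitution at C6. In step count, building the C24 pentaene A2 with its C10 centre is expected to cost at least as much as steps 1 to 6.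

Alternative 2: O–C10 and C10–C11 of the tetrahydrofuran are cut, leading to the diazoketone A4, an allyl ether of the C7 carbinol.
- Forward key step: Cu(acac)2 would decompose A4 to a copper carbenoid at C10, the ether oxygen would close a five-membered oxonium ylide, and a [2,3]-shift of the allyl group would give the trans-2,5-disubstituted tetrahydrofuran-3-one A3.
- In its favour: one centre (C7, available from the chiral pool) controls C10 through a compact cyclic transition state, and the ring and a C–C bond form in one catalytic step.
- Against it here: A3 carries a C9 ketone that the target lacks and only a three-carbon stub at C10, so deoxygenation and chain extension to C17 must follow. A diazoketone must be made and handled. The plan does not address the peroxide ring, for which a second strategy (for example the chosen one, entered at 7) would still be needed.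
- Comparison: for the trans relationship at C7/C10 the alternative is the equal of step 3, since both rely on one existing centre. Mechanistically both are metal-catalysed ring closures (ylide rearrangement there, alkoxide addition to an alkene here). In step economy the chosen plan is better, because step 3 gives the ring at the correct oxidation level with the C11–C17 chain already attached.

Alternative 3: Both rings are cut at once, O–C6 of the dioxane and O–C10 of the tetrahydrofuran, leading to the open-chain C3 hydroperoxide A6 with a cis C6–C7 epoxide and a C10 mesylate.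
- Forward key step: acid would make the hydroperoxide open the epoxide at C6 in a 6-exo manner, and base would then let the freed C7 oxygen displace the mesylate in a 5-exo manner. This would give the dioxane–tetrahydrofuran A5 with the complete chain and C1 as a silyl ether.
- In its favour: C3, C6, C7 and C10 all come from defined acyclic centres through stereospecific steps (inversion at C6 and C10), so neither a C6 epimer mixture nor a C3 equilibration arises. The polyene is in place before the peroxide, so no Wittig chemistry is needed next to the O–O bond.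
- Against it here: an enantiopure secondary hydroperoxide must be made and carried alongside an epoxide and a sulfonate. The conjugated diene must survive the hydroperoxide (radical chain oxidation) and the acid. The regiochemistry of epoxide opening (6-exo against 7-endo) is open. The basic second stage exposes the new peroxide to Kornblum–DeLaMare fragmentation. C1 must afterwards be oxidised from the silyl ether level to the acid in the presence of the triene.
- Comparison: in stereocontrol the alternative is better than the chosen plan at C6 and C3, and it is also better at keeping phosphines away from the peroxide. Mechanistically it is ionic and stereospecific where the chosen key step is radical and convergent, which helps selectivity but increases the number of sensitive functions that must coexist. In step economy the long linear construction of A6 is expected to exceed the sixteen steps planned here.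

Key step: step 7

Remark: 3 is taken as a purchasable enantiopure epoxide (otherwise the unreacted enantiomer from hydrolytic kinetic resolution of the racemate), and Co(modp)2 is prepared beforehand from Co(OAc)2 and the diketonate ligand.

## Route

Step 1
Reactants: 1 6-bromohexan-1-ol
Product: 2 tert-butyl[(6-bromohexyl)oxy]diphenylsilane
Conditions: TBDPSCl, imidazole, CH2Cl2, 0 °C to rt
Reagents that add atoms: tert-butyl(chloro)diphenylsilane, CC(C)(C)[Si](Cl)(c1ccccc1)c1ccccc1
Why: Imidazole-assisted silylation of a primary alcohol; the bulky silyl ether should survive Grignard formation, oxidation, ylide, Lewis acid and radical steps and is removed late by fluoride without touching the peroxide.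

Step 2
Reactants: 2 tert-butyl[(6-bromohexyl)oxy]diphenylsilane; 3 (2S)-2-(but-3-en-1-yl)oxirane
Product: 5 (5R)-12-[(tert-butyldiphenylsilyl)oxy]dodec-1-en-5-ol, via Grignard reagent 4 (not isolated)
Conditions: Mg, THF, rt to 40 °C; then CuI (10 mol%), 3, THF, −30 to 0 °C; aq. NH4Cl
Reagents that add atoms: none
Why: Copper-catalysed SN2 opening of a terminal epoxide by a primary alkyl Grignard reagent at the unsubstituted carbon; C10 is not a reacting centre, so the S epoxide gives the 5R carbinol (the descriptor changes through priorities only).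

Step 3
Reactants: 5 (5R)-12-[(tert-butyldiphenylsilyl)oxy]dodec-1-en-5-ol
Product: 6 [(2S,5R)-5-{7-[(tert-butyldiphenylsilyl)oxy]heptyl}oxolan-2-yl]methanol
Conditions: Co(modp)2 (15 mol%; modp = 1-morpholinocarbamoyl-4,4-dimethylpentane-1,3-dionate), O2 (1 atm), t-BuOOH (10 mol%), i-PrOH, 55 °C
Reagents that add atoms: dioxygen, O=O
Why: Mukaiyama aerobic oxidative cyclisation of a 1-substituted pent-4-en-1-ol; the cobalt-bound alkoxide adds to the terminal alkene with an inherent 2,5-trans preference, so the C10 centre sets C7 as S, and the exocyclic carbon radical is oxygenated and reduced to the primary alcohol.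

Step 4
Reactants: 6 [(2S,5R)-5-{7-[(tert-butyldiphenylsilyl)oxy]heptyl}oxolan-2-yl]methanol
Product: 7 (2S,5R)-5-{7-[(tert-butyldiphenylsilyl)oxy]heptyl}oxolane-2-carbaldehyde
Conditions: Dess–Martin periodinane, CH2Cl2, 0 °C to rt; used crude at once
Reagents that add atoms: none
Why: Dess–Martin oxidation under non-enolising conditions should give the α-alkoxy aldehyde without disturbing C7.

Step 5
Reactants: 7 (2S,5R)-5-{7-[(tert-butyldiphenylsilyl)oxy]heptyl}oxolane-2-carbaldehyde; 8 cyclopropyldiphenylsulfonium tetrafluoroborate
Product: 11 2-[(2S,5R)-5-{7-[(tert-butyldiphenylsilyl)oxy]heptyl}oxolan-2-yl]cyclobutan-1-one (both C2 epimers), via diphenylsulfonium cyclopropylide 9 (not isolated), via oxaspiropentane 10 (not isolated)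
Conditions: 8, KN(SiMe3)2, DME, −50 °C; add 7, −50 to 0 °C; aqueous work-up; crude 10, LiBF4 (0.3 equiv), toluene/THF, 25–50 °C
Reagents that add atoms: none
Why: Trost cyclobutanone annulation: the preformed sulfur ylide adds to the aldehyde and closes to the oxaspiropentane, and Li+ promotes the cyclopropylcarbinyl-to-cyclobutyl (semipinacol) shift in which C5 migrates to C6; pre-forming the ylide keeps the aldehyde away from free base, and the configuration created at C6 is irrelevant.

Step 6
Reactants: 11 2-[(2S,5R)-5-{7-[(tert-butyldiphenylsilyl)oxy]heptyl}oxolan-2-yl]cyclobutan-1-one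
Product: 12 2-[(2S,5R)-5-{7-[(tert-butyldiphenylsilyl)oxy]heptyl}oxolan-2-yl]cyclobutan-1-ol (all cyclobutane diastereomers)
Conditions: NaBH4, MeOH, 0 °C
Reagents that add atoms: none
Why: Borohydride reduction of the strained ketone is fast at 0 °C and should outrun β-elimination of the C7 oxygen; the diastereomer mixture is used as such because all isomers converge in step 7.

Step 7
Reactants: 12 2-[(2S,5R)-5-{7-[(tert-butyldiphenylsilyl)oxy]heptyl}oxolan-2-yl]cyclobutan-1-ol
Product: 14 (6S)-6-[(2S,5R)-5-{7-[(tert-butyldiphenylsilyl)oxy]heptyl}oxolan-2-yl]-1,2-dioxan-3-ol (both C3 anomers), via hydroperoxy aldehyde 13 (not isolated)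
Conditions: Co(acac)2 (0.2 equiv), O2 (1 atm), CH2Cl2, 25–35 °C; chromatography to remove the 6R epimer
Reagents that add atoms: dioxygen, O=O
Why: Divalent cobalt and O2 give a trivalent cobalt species that exchanges with the cyclobutanol O–H; homolysis of the Co–O bond releases the cyclobutyloxy radical, whose strain-driven β-scission breaks C3–C6 to leave the C3 aldehyde and a secondary radical at C6. That radical captures O2, the peroxyl radical is reduced by divalent cobalt and protonated by a further molecule of 12 to give the hydroperoxy aldehyde 13, and the cobalt alkoxide formed in this exchange carries the chain. The dioxane ring then closes by 6-exo-trig addition of the C6 hydroperoxide to the C3 carbonyl, so O–C6 forms first and O–C3 second. The closest known reaction type is the cobalt-catalysed aerobic oxidative ring expansion of cyclobutanols to 1,2-dioxan-3-ols, related to the Mukaiyama–Isayama peroxidation. The new C6 centre is fixed at the moment of O2 capture; the only controlling element is the adjacent C7 centre, which is expected to give a weak bias at best, so both C6 epimers should form and the 6S epimer is isolated by chromatography (if the anomer pairs overlap, the mixture is carried to 18 and separated there). C3 is a hemiacetal centre and is left as an anomer mixture because step 9 erases it. The step needs regioselective scission (C3–C6 rather than C3–C4), secured by the C6 substituent that makes the resulting radical secondary rather than primary, and chemoselectivity, secured by the absence of any alkene and by the inert silyl ether; all diastereomers of 12 converge on the same radical.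

Step 8
Reactants: 14 (6S)-6-[(2S,5R)-5-{7-[(tert-butyldiphenylsilyl)oxy]heptyl}oxolan-2-yl]-1,2-dioxan-3-ol
Product: 15 (6S)-6-[(2S,5R)-5-{7-[(tert-butyldiphenylsilyl)oxy]heptyl}oxolan-2-yl]-1,2-dioxan-3-yl acetate (both C3 anomers)
Conditions: Ac2O, pyridine, DMAP (cat.), CH2Cl2, 0 °C
Reagents that add atoms: acetic anhydride, CC(=O)OC(C)=O
Why: O-acylation of the peroxy-hemiacetal hydroxyl traps the cyclic form as an ionisable peroxy-acetal acetate; both anomers are usable because ionisation removes the C3 centre.

Step 9
Reactants: 15 (6S)-6-[(2S,5R)-5-{7-[(tert-butyldiphenylsilyl)oxy]heptyl}oxolan-2-yl]-1,2-dioxan-3-yl acetate; 16 tert-butyl[(1-methoxyethenyl)oxy]dimethylsilane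
Product: 17 methyl 2-[(6S)-6-[(2S,5R)-5-{7-[(tert-butyldiphenylsilyl)oxy]heptyl}oxolan-2-yl]-1,2-dioxan-3-yl]acetate (C3 epimers)
Conditions: 16 (2.5 equiv), Me3SiOTf (0.3 equiv), CH2Cl2, −78 to −40 °C
Reagents that add atoms: none
Why: Lewis-acid ionisation to the cyclic peroxycarbenium ion and Mukaiyama-type addition of the silyl ketene acetal at C3, a known C–C bond formation of peroxy-acetals; axial attack on the half-chair with the C6 substituent pseudo-equatorial is expected to favour the 3,6-cis epimer, so the mixture goes into the equilibration.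

Step 10
Reactants: 17 methyl 2-[(6S)-6-[(2S,5R)-5-{7-[(tert-butyldiphenylsilyl)oxy]heptyl}oxolan-2-yl]-1,2-dioxan-3-yl]acetate (C3 epimers)
Product: 18 methyl 2-[(3S,6S)-6-[(2S,5R)-5-{7-[(tert-butyldiphenylsilyl)oxy]heptyl}oxolan-2-yl]-1,2-dioxan-3-yl]acetate
Conditions: NaOMe (0.2 equiv), MeOH, 0 °C to rt, monitored; AcOH quench; chromatography, cis isomer recycled
Reagents that add atoms: none
Why: Reversible E1cB opening (retro-oxa-Michael) to the C6 hydroperoxide and the (E)-enoate, followed by 6-exo-trig re-addition, equilibrates C3; the 3,6-trans isomer with both substituents equatorial should be the thermodynamic product, which sets C3 as S.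

Step 11
Reactants: 18 methyl 2-[(3S,6S)-6-[(2S,5R)-5-{7-[(tert-butyldiphenylsilyl)oxy]heptyl}oxolan-2-yl]-1,2-dioxan-3-yl]acetate
Product: 19 methyl 2-[(3S,6S)-6-[(2S,5R)-5-(7-hydroxyheptyl)oxolan-2-yl]-1,2-dioxan-3-yl]acetate
Conditions: HF·pyridine, pyridine, THF, 0 °C to rt
Reagents that add atoms: none
Why: Fluoride cleavage of the silyl ether under buffered, non-basic conditions that should leave the peroxide, the ester and the C3 centre untouched.

Step 12
Reactants: 19 methyl 2-[(3S,6S)-6-[(2S,5R)-5-(7-hydroxyheptyl)oxolan-2-yl]-1,2-dioxan-3-yl]acetate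
Product: 20 methyl 2-[(3S,6S)-6-[(2S,5R)-5-(7-iodoheptyl)oxolan-2-yl]-1,2-dioxan-3-yl]acetate
Conditions: PPh3 and I2 premixed (slight excess of I2), imidazole, CH2Cl2, 0 °C
Reagents that add atoms: iodine, II
Why: Appel-type iodination of a primary alcohol through the preformed iodophosphonium species, so that no free phosphine meets the peroxide.

Step 13
Reactants: 20 methyl 2-[(3S,6S)-6-[(2S,5R)-5-(7-iodoheptyl)oxolan-2-yl]-1,2-dioxan-3-yl]acetate
Product: 21 {7-[(2R,5S)-5-[(3S,6S)-6-(2-methoxy-2-oxoethyl)-1,2-dioxan-3-yl]oxolan-2-yl]heptyl}triphenylphosphonium iodide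
Conditions: PPh3 (1.5 equiv), MeCN, 50 °C, dark; stopped at full conversion of 20
Reagents that add atoms: triphenylphosphine, c1ccc(P(c2ccccc2)c2ccccc2)cc1
Why: SN2 quaternisation of triphenylphosphine by a primary iodide; an unstrained dialkyl peroxide is expected to react with the phosphine much more slowly than the iodide does at this temperature.

Step 14
Reactants: 22 pent-4-enal; 23 (triphenylphosphoranylidene)acetaldehyde
Product: 24 (2E)-hepta-2,6-dienal
Conditions: toluene, 80 °C; distillation
Reagents that add atoms: none
Why: Wittig formylolefination with a stabilised ylide gives the E enal; the isolated terminal alkene is inert.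

Step 15
Reactants: 21 {7-[(2R,5S)-5-[(3S,6S)-6-(2-methoxy-2-oxoethyl)-1,2-dioxan-3-yl]oxolan-2-yl]heptyl}triphenylphosphonium iodide; 24 (2E)-hepta-2,6-dienal
Product: 26 methyl 2-[(3S,6S)-6-[(2S,5R)-5-[(7Z,9E)-tetradeca-7,9,13-trien-1-yl]oxolan-2-yl]-1,2-dioxan-3-yl]acetate, via phosphonium ylide 25 (not isolated)
Conditions: NaN(SiMe3)2 (0.95 equiv), THF, −78 °C; then 24 (1.3 equiv), −78 to 0 °C
Reagents that add atoms: none
Why: Salt-free Wittig reaction of a non-stabilised ylide with an enal at low temperature should give the Z alkene at C17=C18 while the E C19=C20 bond is retained; a slight deficit of base deprotonates the much more acidic phosphonium α-CH2 rather than C2, so the β-peroxy ester is not opened.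

Step 16
Reactants: 26 methyl 2-[(3S,6S)-6-[(2S,5R)-5-[(7Z,9E)-tetradeca-7,9,13-trien-1-yl]oxolan-2-yl]-1,2-dioxan-3-yl]acetate
Product: 27 2-[(3S,6S)-6-[(2S,5R)-5-[(7Z,9E)-tetradeca-7,9,13-trien-1-yl]oxolan-2-yl]-1,2-dioxan-3-yl]acetic acid
Conditions: LiOH·H2O, THF/H2O (3:1), 0 °C to rt; 1 M HCl to pH 4 at 0 °C
Reagents that add atoms: lithium hydroxide, [Li+].[OH-]
Why: Ester saponification by hydroxide at 0 °C should be faster than enolisation at C2 or attack on the dialkyl peroxide; careful acidification gives the acid without isomerising the diene.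

## Compound list

1 | 6-bromohexan-1-ol | OCCCCCCBr | starting material
2 | tert-butyl[(6-bromohexyl)oxy]diphenylsilane | CC(C)(C)[Si](c1ccccc1)(c1ccccc1)OCCCCCCBr | intermediate
3 | (2S)-2-(but-3-en-1-yl)oxirane | C=CCC[C@H]1CO1 | starting material
4 | {6-[(tert-butyldiphenylsilyl)oxy]hexyl}magnesium bromide | CC(C)(C)[Si](c1ccccc1)(c1ccccc1)OCCCCCC[Mg]Br | intermediate
5 | (5R)-12-[(tert-butyldiphenylsilyl)oxy]dodec-1-en-5-ol | CC(C)(C)[Si](c1ccccc1)(c1ccccc1)OCCCCCCC[C@@H](O)CCC=C | intermediate
6 | [(2S,5R)-5-{7-[(tert-butyldiphenylsilyl)oxy]heptyl}oxolan-2-yl]methanol | CC(C)(C)[Si](c1ccccc1)(c1ccccc1)OCCCCCCC[C@@H]1CC[C@@H](CO)O1 | intermediate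
7 | (2S,5R)-5-{7-[(tert-butyldiphenylsilyl)oxy]heptyl}oxolane-2-carbaldehyde | CC(C)(C)[Si](c1ccccc1)(c1ccccc1)OCCCCCCC[C@@H]1CC[C@@H](C=O)O1 | intermediate
8 | cyclopropyldiphenylsulfonium tetrafluoroborate | F[B-](F)(F)F.c1ccc([S+](c2ccccc2)C2CC2)cc1 | starting material
9 | diphenylsulfonium cyclopropylide | c1ccc([S+](c2ccccc2)[C-]2CC2)cc1 | intermediate
10 | 2-[(2S,5R)-5-{7-[(tert-butyldiphenylsilyl)oxy]heptyl}oxolan-2-yl]-1-oxaspiro[2.2]pentane (both C2 epimers) | CC(C)(C)[Si](c1ccccc1)(c1ccccc1)OCCCCCCC[C@@H]1CC[C@@H](C2OC23CC3)O1 | intermediate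
11 | 2-[(2S,5R)-5-{7-[(tert-butyldiphenylsilyl)oxy]heptyl}oxolan-2-yl]cyclobutan-1-one (both C2 epimers) | CC(C)(C)[Si](c1ccccc1)(c1ccccc1)OCCCCCCC[C@@H]1CC[C@@H](C2CCC2=O)O1 | intermediate
12 | 2-[(2S,5R)-5-{7-[(tert-butyldiphenylsilyl)oxy]heptyl}oxolan-2-yl]cyclobutan-1-ol (all cyclobutane diastereomers) | CC(C)(C)[Si](c1ccccc1)(c1ccccc1)OCCCCCCC[C@@H]1CC[C@@H](C2CCC2O)O1 | intermediate
13 | (4S)-4-hydroperoxy-4-[(2S,5R)-5-{7-[(tert-butyldiphenylsilyl)oxy]heptyl}oxolan-2-yl]butanal | CC(C)(C)[Si](c1ccccc1)(c1ccccc1)OCCCCCCC[C@@H]1CC[C@@H]([C@@H](OO)CCC=O)O1 | intermediate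
14 | (6S)-6-[(2S,5R)-5-{7-[(tert-butyldiphenylsilyl)oxy]heptyl}oxolan-2-yl]-1,2-dioxan-3-ol (both C3 anomers) | CC(C)(C)[Si](c1ccccc1)(c1ccccc1)OCCCCCCC[C@@H]1CC[C@@H]([C@@H]2CCC(O)OO2)O1 | intermediate
15 | (6S)-6-[(2S,5R)-5-{7-[(tert-butyldiphenylsilyl)oxy]heptyl}oxolan-2-yl]-1,2-dioxan-3-yl acetate (both C3 anomers) | CC(C)(C)[Si](c1ccccc1)(c1ccccc1)OCCCCCCC[C@@H]1CC[C@@H]([C@@H]2CCC(OC(C)=O)OO2)O1 | intermediate
16 | tert-butyl[(1-methoxyethenyl)oxy]dimethylsilane | C=C(OC)O[Si](C)(C)C(C)(C)C | starting material
17 | methyl 2-[(6S)-6-[(2S,5R)-5-{7-[(tert-butyldiphenylsilyl)oxy]heptyl}oxolan-2-yl]-1,2-dioxan-3-yl]acetate (C3 epimers) | CC(C)(C)[Si](c1ccccc1)(c1ccccc1)OCCCCCCC[C@@H]1CC[C@@H]([C@@H]2CCC(CC(=O)OC)OO2)O1 | intermediate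
18 | methyl 2-[(3S,6S)-6-[(2S,5R)-5-{7-[(tert-butyldiphenylsilyl)oxy]heptyl}oxolan-2-yl]-1,2-dioxan-3-yl]acetate | CC(C)(C)[Si](c1ccccc1)(c1ccccc1)OCCCCCCC[C@@H]1CC[C@@H]([C@@H]2CC[C@@H](CC(=O)OC)OO2)O1 | intermediate
19 | methyl 2-[(3S,6S)-6-[(2S,5R)-5-(7-hydroxyheptyl)oxolan-2-yl]-1,2-dioxan-3-yl]acetate | OCCCCCCC[C@@H]1CC[C@@H]([C@@H]2CC[C@@H](CC(=O)OC)OO2)O1 | intermediate
20 | methyl 2-[(3S,6S)-6-[(2S,5R)-5-(7-iodoheptyl)oxolan-2-yl]-1,2-dioxan-3-yl]acetate | ICCCCCCC[C@@H]1CC[C@@H]([C@@H]2CC[C@@H](CC(=O)OC)OO2)O1 | intermediate
21 | {7-[(2R,5S)-5-[(3S,6S)-6-(2-methoxy-2-oxoethyl)-1,2-dioxan-3-yl]oxolan-2-yl]heptyl}triphenylphosphonium iodide | [I-].c1ccc(cc1)[P+](c1ccccc1)(c1ccccc1)CCCCCCC[C@@H]1CC[C@@H]([C@@H]2CC[C@@H](CC(=O)OC)OO2)O1 | intermediate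
22 | pent-4-enal | C=CCCC=O | starting material
23 | (triphenylphosphoranylidene)acetaldehyde | O=CC=P(c1ccccc1)(c1ccccc1)c1ccccc1 | starting material
24 | (2E)-hepta-2,6-dienal | C=CCC/C=C/C=O | intermediate
25 | methyl 2-[(3S,6S)-6-[(2S,5R)-5-[7-(triphenylphosphoranylidene)heptyl]oxolan-2-yl]-1,2-dioxan-3-yl]acetate | c1ccc(cc1)P(c1ccccc1)(c1ccccc1)=CCCCCCC[C@@H]1CC[C@@H]([C@@H]2CC[C@@H](CC(=O)OC)OO2)O1 | intermediate
26 | methyl 2-[(3S,6S)-6-[(2S,5R)-5-[(7Z,9E)-tetradeca-7,9,13-trien-1-yl]oxolan-2-yl]-1,2-dioxan-3-yl]acetate | C=CCC/C=C/C=C\CCCCCC[C@@H]1CC[C@@H]([C@@H]2CC[C@@H](CC(=O)OC)OO2)O1 | intermediate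
27 | 2-[(3S,6S)-6-[(2S,5R)-5-[(7Z,9E)-tetradeca-7,9,13-trien-1-yl]oxolan-2-yl]-1,2-dioxan-3-yl]acetic acid | C=CCC/C=C/C=C\CCCCCC[C@@H]1CC[C@@H]([C@@H]2CC[C@@H](CC(=O)O)OO2)O1 | target

## Step count and least certain steps

Total step count: 16. Longest linear sequence: 15 steps (steps 1–13, 15 and 16, from 1); step 14 is a one-step side branch.

Step 7 (key step). Dioxygen is likely to be captured at C6 with little facial preference, because the only control element is the neighbouring C7 centre of a freely rotating radical. Each C6 epimer also appears as an anomer pair, so the separation may be inefficient. In addition, cobalt may divert the secondary carbinol to simple dehydrogenation back to 11 or degrade the hydroperoxide in a Fenton-type manner. The fallback introduces the C6 peroxide by a stereospecific ionic substitution; it sets out from 7 and comes back to the route at 14. The Grignard reagent from 2-(2-bromoethyl)-1,3-dioxolane is transmetallated with ClTi(OiPr)3 so that addition to 7 follows the non-chelation (Felkin–Anh) course. This should give the erythro carbinol (1R)-3-(1,3-dioxolan-2-yl)-1-[(2S,5R)-5-{7-[(tert-butyldiphenylsilyl)oxy]heptyl}oxolan-2-yl]propan-1-ol F1. Mesylation (MsCl, Et3N) gives the methanesulfonate of that carbinol F2. Displacement with 2-methoxypropan-2-yl hydroperoxide and CsOH in DMF (SN2, inversion) gives the 6S peroxyketal tert-butyl{[7-[(2R,5S)-5-[(1S)-3-(1,3-dioxolan-2-yl)-1-[(2-methoxypropan-2-yl)peroxy]propyl]oxolan-2-yl]heptyl]oxy}diphenylsilane F3. Aqueous acid then removes the perketal and the dioxolane, and the hydroperoxy aldehyde 13 closes to 14 as a single C6 epimer. The price is a slow substitution at the hindered C6.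

Step 10. The C2 enolate that mediates ring opening may attack the O–O bond instead (3-exo closure to a glycidic ester with irreversible loss of the peroxide). Alternatively, base-induced Kornblum–DeLaMare fragmentation at C6–H may outrun a slow equilibration. The fallback places the acetic arm on C3 before the peroxide ring exists and sets C3 by kinetic hydride delivery; it sets out from 11 and comes back at 18. Reformatsky addition (BrCH2CO2Me, Zn, THF) to 11 gives the tertiary cyclobutanol methyl 2-{1-hydroxy-2-[(2S,5R)-5-{7-[(tert-butyldiphenylsilyl)oxy]heptyl}oxolan-2-yl]cyclobutyl}acetate F4. The same Co(acac)2/O2 ring expansion, followed by separation of the C6 epimers, gives the peroxy-hemiketal methyl 2-[(6S)-3-hydroxy-6-[(2S,5R)-5-{7-[(tert-butyldiphenylsilyl)oxy]heptyl}oxolan-2-yl]-1,2-dioxan-3-yl]acetate F5. Et3SiH with Me3SiOTf in CH2Cl2 at −78 °C ionises C3 and delivers hydride axially, which places the acetic arm equatorial and should give 18 directly without any enolate.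

Step 13. The peroxide may be deoxygenated by triphenylphosphine (insertion into the O–O bond) during the hours needed for quaternisation. The fallback builds the diene without a nucleophilic phosphine; it sets out from 19 and comes back at 26. Dess–Martin oxidation gives the aldehyde methyl 2-[(3S,6S)-6-[(2S,5R)-5-(7-oxoheptyl)oxolan-2-yl]-1,2-dioxan-3-yl]acetate F6. Stork–Zhao olefination with Ph3P=CHI (from the iodomethylphosphonium iodide and NaN(SiMe3)2, THF, −78 °C) gives the Z vinyl iodide methyl 2-[(3S,6S)-6-[(2S,5R)-5-[(7Z)-8-iodooct-7-en-1-yl]oxolan-2-yl]-1,2-dioxan-3-yl]acetate F7. Stille coupling with (E)-tributyl(hexa-1,5-dien-1-yl)stannane F8 (from hex-5-en-1-yne by stannylcupration) under Pd2(dba)3/AsPh3 (zerovalent palladium, phosphine-free) should give 26 with both alkene geometries retained.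

Step 5. Configuration at C7 may be lost by enolisation of the α-alkoxy aldehyde under the basic ylide conditions. The ring expansion may also be sluggish, because the positive charge developing at C6 is destabilised by the oxygen on C7. The fallback uses a sulfur-stabilised cation to drive the ring expansion; it sets out from 7 and comes back at 11. Addition of 1-lithio-1-(phenylsulfanyl)cyclopropane (cyclopropyl phenyl sulfide, n-BuLi, THF) at −78 °C, a fast irreversible 1,2-addition, gives the carbinol [1-(phenylsulfanyl)cyclopropyl][(2S,5R)-5-{7-[(tert-butyldiphenylsilyl)oxy]heptyl}oxolan-2-yl]methanol F9. Acid (p-TsOH·H2O, wet toluene) induces the cyclopropylcarbinyl-to-cyclobutyl shift to the thionium ion, whose hydrolysis gives 11.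

## Further compounds

F1 | step 7 | (1R)-3-(1,3-dioxolan-2-yl)-1-[(2S,5R)-5-{7-[(tert-butyldiphenylsilyl)oxy]heptyl}oxolan-2-yl]propan-1-ol | CC(C)(C)[Si](c1ccccc1)(c1ccccc1)OCCCCCCC[C@@H]1CC[C@@H]([C@H](O)CCC2OCCO2)O1
F2 | step 7 | (1R)-3-(1,3-dioxolan-2-yl)-1-[(2S,5R)-5-{7-[(tert-butyldiphenylsilyl)oxy]heptyl}oxolan-2-yl]propyl methanesulfonate | CC(C)(C)[Si](c1ccccc1)(c1ccccc1)OCCCCCCC[C@@H]1CC[C@@H]([C@H](OS(C)(=O)=O)CCC2OCCO2)O1
F3 | step 7 | tert-butyl{[7-[(2R,5S)-5-[(1S)-3-(1,3-dioxolan-2-yl)-1-[(2-methoxypropan-2-yl)peroxy]propyl]oxolan-2-yl]heptyl]oxy}diphenylsilane | CC(C)(C)[Si](c1ccccc1)(c1ccccc1)OCCCCCCC[C@@H]1CC[C@@H]([C@@H](OOC(C)(C)OC)CCC2OCCO2)O1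
F4 | step 10 | methyl 2-{1-hydroxy-2-[(2S,5R)-5-{7-[(tert-butyldiphenylsilyl)oxy]heptyl}oxolan-2-yl]cyclobutyl}acetate (diastereomers) | CC(C)(C)[Si](c1ccccc1)(c1ccccc1)OCCCCCCC[C@@H]1CC[C@@H](C2CCC2(O)CC(=O)OC)O1
F5 | step 10 | methyl 2-[(6S)-3-hydroxy-6-[(2S,5R)-5-{7-[(tert-butyldiphenylsilyl)oxy]heptyl}oxolan-2-yl]-1,2-dioxan-3-yl]acetate (C3 anomers) | CC(C)(C)[Si](c1ccccc1)(c1ccccc1)OCCCCCCC[C@@H]1CC[C@@H]([C@@H]2CCC(O)(CC(=O)OC)OO2)O1
F6 | step 13 | methyl 2-[(3S,6S)-6-[(2S,5R)-5-(7-oxoheptyl)oxolan-2-yl]-1,2-dioxan-3-yl]acetate | O=CCCCCCC[C@@H]1CC[C@@H]([C@@H]2CC[C@@H](CC(=O)OC)OO2)O1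
F7 | step 13 | methyl 2-[(3S,6S)-6-[(2S,5R)-5-[(7Z)-8-iodooct-7-en-1-yl]oxolan-2-yl]-1,2-dioxan-3-yl]acetate | I/C=C\CCCCCC[C@@H]1CC[C@@H]([C@@H]2CC[C@@H](CC(=O)OC)OO2)O1
F8 | step 13 | (E)-tributyl(hexa-1,5-dien-1-yl)stannane | C=CCC/C=C/[Sn](CCCC)(CCCC)CCCC
F9 | step 5 | [1-(phenylsulfanyl)cyclopropyl][(2S,5R)-5-{7-[(tert-butyldiphenylsilyl)oxy]heptyl}oxolan-2-yl]methanol (carbinol epimers) | CC(C)(C)[Si](c1ccccc1)(c1ccccc1)OCCCCCCC[C@@H]1CC[C@@H](C(O)C2(Sc3ccccc3)CC2)O1
A1 | alternative 1 | methyl (2E,6R)-6-hydroxy-6-[(2S,5R)-5-[(7Z,9E)-tetradeca-7,9,13-trien-1-yl]oxolan-2-yl]hex-2-enoate | C=CCC/C=C/C=C\CCCCCC[C@@H]1CC[C@@H]([C@H](O)CC/C=C/C(=O)OC)O1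
A2 | alternative 1 | methyl (2E,6Z,10R,17Z,19E)-10-hydroxytetracosa-2,6,17,19,23-pentaenoate | C=CCC/C=C/C=C\CCCCCC[C@@H](O)CC/C=C\CC/C=C/C(=O)OC
A3 | alternative 2 | (2R,5S)-5-{[(tert-butyldiphenylsilyl)oxy]methyl}-2-(prop-2-en-1-yl)oxolan-3-one | C=CC[C@@H]1C(=O)C[C@@H](CO[Si](c2ccccc2)(c2ccccc2)C(C)(C)C)O1
A4 | alternative 2 | (4S)-5-[(tert-butyldiphenylsilyl)oxy]-1-diazo-4-(prop-2-en-1-yloxy)pentan-2-one | [N-]=[N+]=CC(=O)C[C@H](OCC=C)CO[Si](c1ccccc1)(c1ccccc1)C(C)(C)C
A5 | alternative 3 | tert-butyl{2-[(3S,6S)-6-[(2S,5R)-5-[(7Z,9E)-tetradeca-7,9,13-trien-1-yl]oxolan-2-yl]-1,2-dioxan-3-yl]ethoxy}diphenylsilane | C=CCC/C=C/C=C\CCCCCC[C@@H]1CC[C@@H]([C@@H]2CC[C@@H](CCO[Si](c3ccccc3)(c3ccccc3)C(C)(C)C)OO2)O1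
A6 | alternative 3 | (3S,6R,7S,10S,17Z,19E)-1-[(tert-butyldiphenylsilyl)oxy]-6,7-epoxy-3-hydroperoxytetracosa-17,19,23-trien-10-yl methanesulfonate | CC(C)(C)[Si](c1ccccc1)(c1ccccc1)OCC[C@@H](OO)CC[C@H]1O[C@H]1CC[C@@H](OS(C)(=O)=O)CCCCCC/C=C\C=C\CCC=C
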